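**Retrosynthetic overview**
1. The acetate comes from primary-selective acetylation of a butenolide diol. The butenolide comes from a furan (C–H borylation/oxidation at its less hindered α-CH); the furan stands in for the butenolide until the end.
2. The 1,4-diol and side chain come from a γ-lactone: α-alkylation with 5-bromo-2-methylpent-2-ene, then LiAlH4 opening.
3. Key disconnection: the bond between the carbinol carbon and the ring CH that bears the side chain. A carbene-generated homoenolate of a furan-bound enal attacks a tethered aliphatic aldehyde, closing the eight-membered ring and the cis γ-lactone together.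
4. The furan comes from a propargylic alcohol (anti-carbomagnesiation with vinyl Grignard, DMF), with the enal added by cross-metathesis; the alkyne comes from a seven-membered lactone.
5. Cyclopropane and CHMe come from Corey–Chaykovsky cyclopropanation of (S)-4-methylcyclohexenone (propanal + methyl vinyl ketone), cut open by Baeyer–Villiger. Ring order: cyclohexenone, cyclopropane, (six-ring opened), furan, cyclooctane + γ-lactone in one step, (lactone opened), butenolide.

Assumption: the SMILES is taken as the full definition of the target, absolute configuration as written.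
Labels used in descriptive names: eight-membered ring C1 (CH bearing the side chain), C2 and C3 (the two sp2 carbons, C2 on C1), C4 and C5 (cyclopropane CH, C4 on C3), C6 (CHMe), C7 (CH2), C8 (carbinol CH); C1' is the side-chain CH. Target: 1R,4R,5R,6S,8S,1'S.

**Route**

Step 1
Reactants: 1 propanal; 2 methyl vinyl ketone
Product: 4 (S)-4-methylcyclohex-2-en-1-one, via (S)-2-methyl-5-oxohexanal 3 (not isolated)
Conditions: (R)-2-(methoxydiphenylmethyl)pyrrolidine (5 mol %), ethyl 3,4-dihydroxybenzoate (20 mol %), neat, 4 °C; then LiOH (0.3 equiv), i-PrOH, rt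
Reagents that add atoms: none
Why: enamine Michael addition of propanal to the enone, with the catalyst shielding one enamine face so that the methyl-bearing centre is set as S, followed by intramolecular aldol condensation of the 1,5-keto aldehyde (organocatalytic Michael/aldol, Robinson-type annulation).

Step 2
Reactants: 4 (S)-4-methylcyclohex-2-en-1-one
Product: 5 (1R,5S,6R)-5-methylbicyclo[4.1.0]heptan-2-one
Conditions: Me3S(O)I, NaH, DMSO, rt
Reagents that add atoms: trimethylsulfoxonium iodide, C[S+](C)(C)=O.[I-]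
Why: Corey–Chaykovsky cyclopropanation in which the sulfoxonium ylide adds to the β-carbon anti to the neighbouring C4 methyl group and closes the ring on that face, giving the cis-fused cyclopropane trans to the methyl group.

Step 3
Reactants: 5 (1R,5S,6R)-5-methylbicyclo[4.1.0]heptan-2-one
Product: 6 (1R,6S,7R)-6-methyl-3-oxabicyclo[5.1.0]octan-2-one
Conditions: mCPBA, CH2Cl2, 0 °C → rt
Reagents that add atoms: mCPBA, OOC(=O)c1cccc(Cl)c1
Why: Baeyer–Villiger oxidation in which the ring CH2 (primary alkyl) migrates in preference to the cyclopropyl carbon, so oxygen enters on the CH2 side and no stereocentre is touched.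

Step 4
Reactants: 6 (1R,6S,7R)-6-methyl-3-oxabicyclo[5.1.0]octan-2-one
Product: 8 (3S)-3-[(1R,2R)-2-ethynylcyclopropyl]butan-1-ol, via (1R,6S,7R)-6-methyl-3-oxabicyclo[5.1.0]octan-2-ol 7 (not isolated)
Conditions: iBu2AlH, CH2Cl2, −78 °C; then MeOH, K2CO3, dimethyl (1-diazo-2-oxopropyl)phosphonate, −78 °C → rt
Reagents that add atoms: dimethyl (1-diazo-2-oxopropyl)phosphonate, CC(=O)C(=[N+]=[N-])P(=O)(OC)OC
Why: half-reduction to the lactol and one-pot Seyferth–Gilbert homologation (Ohira–Bestmann reagent) of its open hydroxy aldehyde form, which is faster than epimerisation of the cis-cyclopropane carbaldehyde.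

Step 5
Reactants: 8 (3S)-3-[(1R,2R)-2-ethynylcyclopropyl]butan-1-ol
Product: 9 (3S)-3-[(1R,2R)-2-(3-hydroxyprop-1-yn-1-yl)cyclopropyl]butan-1-ol
Conditions: n-BuLi (2.2 equiv), THF, −78 °C; (CH2O)n, −78 °C → rt
Reagents that add atoms: paraformaldehyde (reacts as formaldehyde), C=O
Why: addition of the lithium acetylide (alkoxide–acetylide dianion) to formaldehyde.

Step 6
Reactants: 9 (3S)-3-[(1R,2R)-2-(3-hydroxyprop-1-yn-1-yl)cyclopropyl]butan-1-ol; 10 vinylmagnesium chloride
Product: 12 (3S)-3-[(1R,2R)-2-(4-ethenylfuran-3-yl)cyclopropyl]butan-1-ol, via 2,5-dihydrofuran-2-ol 11 (not isolated)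
Conditions: CH2=CHMgCl (5 equiv), THF–cyclohexane, reflux; DMF, 0 °C → rt; aq. HCl work-up, then TsOH (cat.), CH2Cl2, rt
Reagents that add atoms: N,N-dimethylformamide, CN(C)C=O
Why: magnesium-alkoxide-directed anti-carbomagnesiation of the propargylic alcohol (vinyl to the carbon next to CH2O, magnesium to the cyclopropyl-bearing carbon), formylation of the alkenylmagnesium by DMF, and acid-catalysed dehydration of the cyclic hemiacetal to the 3,4-disubstituted furan.

Step 7
Reactants: 12 (3S)-3-[(1R,2R)-2-(4-ethenylfuran-3-yl)cyclopropyl]butan-1-ol; 13 (E)-crotonaldehyde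
Product: 14 (2E)-3-{4-[(1R,2R)-2-[(2S)-4-hydroxybutan-2-yl]cyclopropyl]furan-3-yl}prop-2-enal
Conditions: second-generation Hoveyda–Grubbs catalyst RuCl2(H2IMes)(=CH–C6H4–2-OiPr) (5 mol %), CH2Cl2, 40 °C
Reagents that add atoms: none
Why: olefin cross-metathesis of the styrene-like vinylfuran with an enal partner, giving the thermodynamically preferred E-enal.

Step 8
Reactants: 14 (2E)-3-{4-[(1R,2R)-2-[(2S)-4-hydroxybutan-2-yl]cyclopropyl]furan-3-yl}prop-2-enal
Product: 15 (2E)-3-{4-[(1R,2R)-2-[(2S)-4-oxobutan-2-yl]cyclopropyl]furan-3-yl}prop-2-enal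
Conditions: Dess–Martin periodinane, pyridine, CH2Cl2, 0 °C → rt
Reagents that add atoms: none
Why: Dess–Martin oxidation of the primary alcohol to the aldehyde under buffered conditions that leave the furan and the enal untouched.

Step 9
Reactants: 15 (2E)-3-{4-[(1R,2R)-2-[(2S)-4-oxobutan-2-yl]cyclopropyl]furan-3-yl}prop-2-enal
Product: 16 tricyclic furan γ-lactone (1R,4R,5R,6S,8S): furan fused at C2–C3; cyclopropane cis-fused at C4–C5; γ-lactone cis-fused at C8 (O) and C1 (CH2C=O)
Conditions: 1,3-dimesitylimidazolium chloride (15 mol %), DBU (12 mol %), THF, 0.005 M (slow addition), 40 °C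
Reagents that add atoms: none
Why: Proposed new method: the N-mesityl carbene adds to the enal and the Breslow intermediate reacts as a homoenolate whose β-carbon C1 (normally an acceptor carbon) attacks the tethered aldehyde carbon C8, after which the C8 alkoxide is acylated by the acyl azolium to close the cis γ-lactone and release the carbene; the flat furan and the cis-cyclopropane hold the chain ends together, the tether reaches C1 only when the C4–C5 and forming C1–C8 bonds lie on one face of the furan with the hydrogens on C1 and C4 turned toward each other (H-1 cis to the cyclopropane hydrogens, C1 R), and the hydrogen-bonded syn addition usual for this annulation puts O-8 cis to the acyl arm (C8 S); the closest known reaction type is the carbene-catalysed homoenolate [3+2] annulation of enals with aldehydes to γ-butyrolactones, known intermolecularly and for intramolecular five- and six-membered ring closures.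

Step 10
Reactants: 16 tricyclic furan γ-lactone; 17 5-bromo-2-methylpent-2-ene
Product: 18 α-(4-methylpent-3-enyl) tricyclic furan γ-lactone (1R,4R,5R,6S,8S,1'S)
Conditions: LiN(iPr)2, THF, −78 °C; then 17, HMPA, −78 → −20 °C
Reagents that add atoms: none
Why: lactone enolate alkylation (SN2) on the face opposite the two cis substituents at the β- and γ-carbons, which sets C1' as S (side chain trans to the furan-bearing carbon).

Step 11
Reactants: 18 α-(4-methylpent-3-enyl) tricyclic furan γ-lactone
Product: 19 furan diol (1R,4R,5R,6S,8S,1'S): C8–OH and C1–CH(CH2OH)CH2CH2CH=C(CH3)2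
Conditions: LiAlH4, THF, 0 °C
Reagents that add atoms: none
Why: hydride reduction of the γ-lactone to the 1,4-diol, which affects no stereocentre and leaves the furan intact.

Step 12
Reactants: 19 furan diol
Product: 21 butenolide diol (O-deacetyl target; 1R,4R,5R,6S,8S,1'S), via furyl pinacol boronate 20 (not isolated)
Conditions: [Ir(OMe)(cod)]2 (3 mol %), 4,4'-di-tert-butyl-2,2'-bipyridine (6 mol %), B2pin2 (1.5 equiv), THF, 50 °C; then NaBO3·4H2O, THF–H2O, rt
Reagents that add atoms: bis(pinacolato)diboron, CC1(C)OB(OC1(C)C)B1OC(C)(C)C(C)(C)O1 (boron stays only in 20); sodium perborate, [Na+].[O-]OB=O (oxygen)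
Why: iridium-catalysed C–H borylation at the less hindered furan α-CH (next to the small cyclopropyl carbon, not next to the branched C1, whose hydroxyls are O-borylated in the flask), then perborate oxidation of the 2-furyl boronate to the 2-hydroxyfuran, which tautomerises to the conjugated butenolide with C=O on C3.

Step 13
Reactants: 21 butenolide diol
Product: 22 CNP0267808.2
Conditions: Ac2O (1.05 equiv), pyridine, CH2Cl2, −20 °C
Reagents that add atoms: acetic anhydride, CC(=O)OC(C)=O
Why: selective acylation of the unhindered primary hydroxyl over the hindered secondary ring hydroxyl at low temperature.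

**Compound list**
1 | propanal | CCC=O | starting material
2 | methyl vinyl ketone (but-3-en-2-one) | CC(=O)C=C | starting material
3 | (S)-2-methyl-5-oxohexanal | O=C[C@@H](C)CCC(C)=O | intermediate (not isolated)
4 | (S)-4-methylcyclohex-2-en-1-one | O=C1C=C[C@@H](C)CC1 | intermediate
5 | (1R,5S,6R)-5-methylbicyclo[4.1.0]heptan-2-one | O=C1[C@@H]2C[C@@H]2[C@@H](C)CC1 | intermediate
6 | (1R,6S,7R)-6-methyl-3-oxabicyclo[5.1.0]octan-2-one | O=C1[C@@H]2C[C@@H]2[C@@H](C)CCO1 | intermediate
7 | (1R,6S,7R)-6-methyl-3-oxabicyclo[5.1.0]octan-2-ol (anomer mixture, in equilibrium with the hydroxy aldehyde) | OC1[C@@H]2C[C@@H]2[C@@H](C)CCO1 | intermediate (not isolated)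
8 | (3S)-3-[(1R,2R)-2-ethynylcyclopropyl]butan-1-ol | C#C[C@@H]1C[C@@H]1[C@@H](C)CCO | intermediate
9 | (3S)-3-[(1R,2R)-2-(3-hydroxyprop-1-yn-1-yl)cyclopropyl]butan-1-ol | OCC#C[C@@H]1C[C@@H]1[C@@H](C)CCO | intermediate
10 | vinylmagnesium chloride | C=C[Mg]Cl | starting material
11 | 4-ethenyl-3-{(1R,2R)-2-[(2S)-4-hydroxybutan-2-yl]cyclopropyl}-2,5-dihydrofuran-2-ol (anomer mixture) | OC1OCC(C=C)=C1[C@@H]1C[C@@H]1[C@@H](C)CCO | intermediate (not isolated)
12 | (3S)-3-[(1R,2R)-2-(4-ethenylfuran-3-yl)cyclopropyl]butan-1-ol | C=Cc1cocc1[C@@H]1C[C@@H]1[C@@H](C)CCO | intermediate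
13 | (E)-crotonaldehyde | C/C=C/C=O | starting material
14 | (2E)-3-{4-[(1R,2R)-2-[(2S)-4-hydroxybutan-2-yl]cyclopropyl]furan-3-yl}prop-2-enal | O=C/C=C/c1cocc1[C@@H]1C[C@@H]1[C@@H](C)CCO | intermediate
15 | (2E)-3-{4-[(1R,2R)-2-[(2S)-4-oxobutan-2-yl]cyclopropyl]furan-3-yl}prop-2-enal | O=C/C=C/c1cocc1[C@@H]1C[C@@H]1[C@@H](C)CC=O | intermediate
16 | tricyclic furan γ-lactone (1R,4R,5R,6S,8S): cyclooctane fused to furan (C2–C3), cis-cyclopropane (C4–C5), cis-γ-lactone (O on C8, CH2C=O on C1), CH3 on C6 | O=C1C[C@@H]2c3cocc3[C@@H]3C[C@@H]3[C@@H](C)C[C@@H]2O1 | intermediate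
17 | 5-bromo-2-methylpent-2-ene | CC(C)=CCCBr | starting material
18 | lactone 16 carrying a 4-methylpent-3-enyl group on the lactone α-carbon C1' (1R,4R,5R,6S,8S,1'S) | O=C1[C@@H](CCC=C(C)C)[C@@H]2c3cocc3[C@@H]3C[C@@H]3[C@@H](C)C[C@@H]2O1 | intermediate
19 | furan diol (1R,4R,5R,6S,8S,1'S): C8–OH, C1–CH(CH2OH)CH2CH2CH=C(CH3)2 | OC[C@@H](CCC=C(C)C)[C@@H]1c2cocc2[C@@H]2C[C@@H]2[C@@H](C)C[C@@H]1O | intermediate
20 | furan diol 19 with a pinacolboryl group on the furan α-carbon next to C3 | OC[C@@H](CCC=C(C)C)[C@@H]1c2coc(B3OC(C)(C)C(C)(C)O3)c2[C@@H]2C[C@@H]2[C@@H](C)C[C@@H]1O | intermediate (not isolated)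
21 | butenolide diol, O-deacetyl target (1R,4R,5R,6S,8S,1'S): lactone C=O on C3, OCH2 on C2 | OC[C@@H](CCC=C(C)C)[C@@H]1C2=C(C(=O)OC2)[C@@H]2C[C@@H]2[C@@H](C)C[C@@H]1O | intermediate
22 | CNP0267808.2, the primary acetate of 21 | CC(=O)OC[C@@H](CCC=C(C)C)[C@@H]1C2=C(C(=O)OC2)[C@@H]2C[C@@H]2[C@@H](C)C[C@@H]1O | target

**Totals and risks**
Total step count: 13. Longest linear sequence: 13 steps, from propanal and methyl vinyl ketone.

Three steps most likely to fail:

Step 9 (eight-membered ring closure by homoenolate annulation; possible oligomers, Stetter or benzoin products, or the wrong diastereomer). The fallback makes the same bond with a samarium ketyl instead of a carbene. It sets out from 12: cross-metathesis with methyl acrylate under the step 7 catalyst gives methyl (2E)-3-{4-[(1R,2R)-2-[(2S)-4-hydroxybutan-2-yl]cyclopropyl]furan-3-yl}prop-2-enoate F1. Dess–Martin oxidation gives methyl (2E)-3-{4-[(1R,2R)-2-[(2S)-4-oxobutan-2-yl]cyclopropyl]furan-3-yl}prop-2-enoate F2. SmI2, HMPA and t-BuOH in THF at high dilution (−78 → 0 °C) then add the aldehyde ketyl to the acrylate β-carbon and the samarium alkoxide lactonises, coming back to the route at 16; the ring-fusion selectivity would have to be checked.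

Step 12 (regioselectivity of the furan C–H borylation). The fallback uses singlet oxygen instead. It sets out from 19: photooxygenation (O2, tetraphenylporphyrin, visible light, CH2Cl2, −78 °C) and then i-Pr2NEt, which removes the less hindered bridgehead hydrogen of the endoperoxide (the one next to the cyclopropyl-bearing carbon), gives the γ-hydroxybutenolide (C=O on C3, hemiacetal CH(OH) on C2) F3. NaBH4 in MeOH at 0 °C followed by acidification reduces the masked aldehyde and relactonises, coming back to the route at 21.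

Step 3 (Baeyer–Villiger regiochemistry; cyclopropyl migration could compete). The fallback cuts the ring by enol ether ozonolysis. It sets out from 5: LiN(iPr)2 and Me3SiCl (enolisation is possible only toward the CH2) give trimethyl{[(1R,5S,6R)-5-methylbicyclo[4.1.0]hept-2-en-2-yl]oxy}silane F4. Ozonolysis with NaBH4 work-up gives (1R,2R)-2-[(2S)-4-hydroxybutan-2-yl]cyclopropane-1-carboxylic acid F5. Me3SiCHN2 in MeOH gives methyl (1R,2R)-2-[(2S)-4-hydroxybutan-2-yl]cyclopropane-1-carboxylate F6. iBu2AlH and then the Ohira–Bestmann reagent with K2CO3 in MeOH, as in step 4, come back to the route at 8.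

**Further compounds**
F1 | step 9 | methyl (2E)-3-{4-[(1R,2R)-2-[(2S)-4-hydroxybutan-2-yl]cyclopropyl]furan-3-yl}prop-2-enoate | COC(=O)/C=C/c1cocc1[C@@H]1C[C@@H]1[C@@H](C)CCO
F2 | step 9 | methyl (2E)-3-{4-[(1R,2R)-2-[(2S)-4-oxobutan-2-yl]cyclopropyl]furan-3-yl}prop-2-enoate | COC(=O)/C=C/c1cocc1[C@@H]1C[C@@H]1[C@@H](C)CC=O
F3 | step 12 | γ-hydroxybutenolide of diol 19 (C=O on C3, CH(OH)–O on C2, hemiacetal epimers) | OC[C@@H](CCC=C(C)C)[C@@H]1C2=C(C(=O)OC2O)[C@@H]2C[C@@H]2[C@@H](C)C[C@@H]1O
F4 | step 3 | trimethyl{[(1R,5S,6R)-5-methylbicyclo[4.1.0]hept-2-en-2-yl]oxy}silane | C[Si](C)(C)OC1[C@@H]2C[C@@H]2[C@@H](C)CC=1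
F5 | step 3 | (1R,2R)-2-[(2S)-4-hydroxybutan-2-yl]cyclopropane-1-carboxylic acid | OC(=O)[C@@H]1C[C@@H]1[C@@H](C)CCO
F6 | step 3 | methyl (1R,2R)-2-[(2S)-4-hydroxybutan-2-yl]cyclopropane-1-carboxylate | COC(=O)[C@@H]1C[C@@H]1[C@@H](C)CCO
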